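**Retrosynthetic overview**

1. Numbering: quinone ring A is C1(=O), C2(OMe), C3, C4(=O), C4a, C8a; benzo ring B is C5(H), C6(guaiacylmethyl), C7(CH3), C8(guaiacyl). The strategy rests on the C7–C8 bond of ring B, the most crowded bond of the skeleton (methyl on C7, aryl on C8, C8 peri to the C1 carbonyl); both carbons can be carried as ketone carbons.
2. Larreantin ⇐ debenzylation ⇐ (KO3S)2NO oxidation of a 2-methoxy-1-naphthol (C4 oxygen introduced last) ⇐ MOM removal and DDQ aromatisation of a 3,4-dihydronaphthalene.
3. Dihydronaphthalene ⇐ intramolecular McMurry coupling forming C7=C8 from a 1,6-diketone (diaryl ketone = future C8, methyl ketone = future C7); this closes ring B onto the arene that later becomes ring A.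
4. Diketone ⇐ oxidation of the product of a B-alkyl Suzuki–Miyaura coupling (C4a–C5 bond) between a bromobenzophenone (o-vanillin: MOM ether, NBS, aryllithium addition, MnO2) and the 9-BBN adduct of a 2-benzyl allylic alcohol. This coupling fixes the site of C–C bond formation, which a Heck arylation through a tertiary alkylpalladium with three β-hydrogen sets would not.
5. Allylic alcohol ⇐ aryl Grignard reagent of O-benzyl-4-bromoguaiacol + 2,3-dibromopropene, then vinyllithium + acetaldehyde. Ring order: ring A arene bought, ring B closed in step 10, ring A oxidised to the quinone in step 13.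

Key step: step 10

Remark on the chemistry: Ar = 4-(benzyloxy)-3-methoxyphenyl. Racemic intermediates with one stereocentre are written with one enantiomer drawn; the single mixture of diastereomers (the Suzuki product) carries no descriptors. The target has no stereocentre, so no stereocontrol is needed.

**Route**

Step 1
Reactants: 1 4-bromo-2-methoxyphenol
Product: 2 1-(benzyloxy)-4-bromo-2-methoxybenzene
Conditions: BnBr, K2CO3, DMF, rt
Reagents that add atoms: benzyl bromide, BrCc1ccccc1
Why: Williamson ether synthesis, in which the phenoxide formed by K2CO3 displaces bromide from benzyl bromide (SN2) while the aryl bromide is inert.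

Step 2
Reactants: 2 1-(benzyloxy)-4-bromo-2-methoxybenzene
Product: 4 1-(benzyloxy)-4-(2-bromoprop-2-en-1-yl)-2-methoxybenzene, via arylmagnesium bromide 3 (not isolated)
Conditions: Mg, THF, 50 °C; then CuI (5 mol %), 2,3-dibromopropene, THF, −20 → 0 °C
Reagents that add atoms: 2,3-dibromopropene, C=C(Br)CBr
Why: Grignard formation followed by copper-catalysed allylic substitution, in which only the allylic bromide is displaced (SN2 and SN2' attack give the same product) and the vinylic bromide does not react.

Step 3
Reactants: 4 1-(benzyloxy)-4-(2-bromoprop-2-en-1-yl)-2-methoxybenzene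
Product: 6 rac-3-(ArCH2)but-3-en-2-ol, via vinyllithium 5 (not isolated)
Conditions: t-BuLi (2.1 equiv), Et2O, −78 °C; then CH3CHO, −78 → 0 °C
Reagents that add atoms: acetaldehyde, CC=O
Why: Bromine–lithium exchange of the vinyl bromide (the second equivalent of t-BuLi destroys t-BuBr) is much faster at −78 °C than deprotonation or attack on the benzyl ether, and 1,2-addition to acetaldehyde gives the allylic alcohol as a racemate whose carbinol centre is oxidised away in step 9.

Step 4
Reactants: 7 o-vanillin (2-hydroxy-3-methoxybenzaldehyde)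
Product: 8 3-methoxy-2-(methoxymethoxy)benzaldehyde
Conditions: MOMCl, i-Pr2NEt, CH2Cl2, 0 °C → rt
Reagents that add atoms: chloromethyl methyl ether, COCCl
Why: O-alkylation of the phenol with MOMCl and a hindered amine base (acetal protection), leaving the aldehyde untouched.

Step 5
Reactants: 8 3-methoxy-2-(methoxymethoxy)benzaldehyde
Product: 9 6-bromo-3-methoxy-2-(methoxymethoxy)benzaldehyde
Conditions: NBS, DMF, rt, dark
Reagents that add atoms: N-bromosuccinimide, O=C1CCC(=O)N1Br
Why: Electrophilic aromatic bromination in which the 2-OMOM group, twisted out of conjugation by its two ortho neighbours, leaves the coplanar 3-methoxy group to direct para to itself (C6), the known outcome for 2,3-dialkoxybenzaldehydes, under neutral conditions that should spare the acetal.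

Step 6
Reactants: 9 6-bromo-3-methoxy-2-(methoxymethoxy)benzaldehyde; 2 1-(benzyloxy)-4-bromo-2-methoxybenzene
Product: 11 rac-Ar[6-bromo-3-methoxy-2-(methoxymethoxy)phenyl]methanol, via aryllithium 10 (not isolated)
Conditions: 2 (1.2 equiv), n-BuLi (1.15 equiv), THF, −78 °C; then 9, THF, −78 → −40 °C
Reagents that add atoms: none
Why: Bromine–lithium exchange of the electron-rich aryl bromide with n-BuLi at −78 °C gives the aryllithium, whose 1,2-addition to the aldehyde is far faster than exchange with the aryl bromide of 9 (the known addition of aryllithiums to 2-bromobenzaldehydes); the racemic carbinol centre is removed in step 7.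

Step 7
Reactants: 11 rac-Ar[6-bromo-3-methoxy-2-(methoxymethoxy)phenyl]methanol
Product: 12 Ar[6-bromo-3-methoxy-2-(methoxymethoxy)phenyl]methanone
Conditions: MnO2, CH2Cl2, rt → reflux
Reagents that add atoms: none
Why: MnO2 oxidation of a doubly benzylic carbinol to the benzophenone under neutral heterogeneous conditions that spare the MOM ether, the benzyl ether and the aryl bromide.

Step 8
Reactants: 6 rac-3-(ArCH2)but-3-en-2-ol; 12 Ar[6-bromo-3-methoxy-2-(methoxymethoxy)phenyl]methanone
Product: 14 4-[2-(ArCO)-4-methoxy-3-(methoxymethoxy)phenyl]-3-(ArCH2)butan-2-ol (mixture of diastereomers), via alkyl-9-BBN borinate 13 (not isolated)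
Conditions: 6, 9-BBN (2.3 equiv), THF, 0 °C → rt; then aq K3PO4, 12, PdCl2(dppf) (5 mol %), DMF, 60 °C
Reagents that add atoms: none
Why: Anti-Markovnikov hydroboration with 9-BBN puts boron on the terminal CH2 (one equivalent is taken up by the hydroxyl group as a borinate, as is usual for free allylic alcohols), and B-alkyl Suzuki–Miyaura coupling with the ortho-acyl-activated aryl bromide then forms the aryl–CH2 bond at a defined carbon; the diaryl ketone is tolerated and the new C3 centre arises as a diastereomer mixture that converges in step 9.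

Step 9
Reactants: 14 4-[2-(ArCO)-4-methoxy-3-(methoxymethoxy)phenyl]-3-(ArCH2)butan-2-ol
Product: 15 rac-4-[2-(ArCO)-4-methoxy-3-(methoxymethoxy)phenyl]-3-(ArCH2)butan-2-one
Conditions: Dess–Martin periodinane, CH2Cl2, rt
Reagents that add atoms: none
Why: Dess–Martin oxidation of the secondary alcohol to the methyl ketone under mild conditions, both diastereomers giving the same racemic 1,6-diketone.

Step 10
Reactants: 15 rac-4-[2-(ArCO)-4-methoxy-3-(methoxymethoxy)phenyl]-3-(ArCH2)butan-2-one
Product: 16 rac-1-Ar-3-(ArCH2)-7-methoxy-8-(methoxymethoxy)-2-methyl-3,4-dihydronaphthalene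
Conditions: TiCl3(DME)1.5, Zn–Cu, DME, reflux; 15 added by syringe pump over 30 h (high dilution), then reflux 6 h
Reagents that add atoms: none
Why: Low-valent titanium made from TiCl3 and Zn–Cu transfers electrons to the easily reduced diaryl ketone and to the methyl ketone; the titanium-bound ketyls join to a titanium pinacolate, which at reflux gives up both oxygen atoms to the metal and leaves the C1=C2 alkene of the dihydronaphthalene (C8=C7 of the target). The closest known reaction type is the intramolecular McMurry coupling of diketones to tetrasubstituted cycloalkenes, together with crossed McMurry couplings of benzophenones with alkyl ketones. Ring B is closed as a six-membered carbocycle by carbonyl–carbonyl coupling of a 1,6-diketone, formally a 6-exo-trig attack of the ketyl carbon on the second carbonyl with both oxygen atoms outside the ring. No stereocentre is created: the new double bond lies in the ring, and the racemic C3 centre is a spectator that disappears in step 11. Intramolecular coupling must win over dimerisation and over simple reduction of the benzophenone, which slow addition at high dilution and the favourable ring size should secure; there is no regiochemical choice because each carbonyl carbon already carries its final substituent (aryl on C1, methyl on C2). Aryl methyl, benzyl and MOM ethers are expected to be spectators with this reagent.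

Step 11
Reactants: 16 rac-1-Ar-3-(ArCH2)-7-methoxy-8-(methoxymethoxy)-2-methyl-3,4-dihydronaphthalene
Product: 17 1-Ar-3-(ArCH2)-7-methoxy-8-(methoxymethoxy)-2-methylnaphthalene
Conditions: DDQ (1.05 equiv), benzene, rt
Reagents that add atoms: none
Why: Dehydrogenation by hydride abstraction with DDQ, fast because the C4–H bond is benzylic and para to the 7-methoxy group and because proton loss from C3 then gives the aromatic ring, so one equivalent at room temperature should act before the side-chain CH2 is attacked; the stereocentre is erased.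

Step 12
Reactants: 17 1-Ar-3-(ArCH2)-7-methoxy-8-(methoxymethoxy)-2-methylnaphthalene
Product: 18 8-Ar-6-(ArCH2)-2-methoxy-7-methylnaphthalen-1-ol
Conditions: HCl, MeOH–THF, 45 °C, under argon
Reagents that add atoms: none
Why: Acid-catalysed acetal exchange (methanolysis of the MOM ether) frees the 1-naphthol, while aryl benzyl and aryl methyl ethers are stable to dilute HCl in methanol.

Step 13
Reactants: 18 8-Ar-6-(ArCH2)-2-methoxy-7-methylnaphthalen-1-ol
Product: 19 8-Ar-6-(ArCH2)-2-methoxy-7-methylnaphthalene-1,4-dione
Conditions: (KO3S)2NO (2.5 equiv), KH2PO4, H2O–acetone, rt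
Reagents that add atoms: potassium nitrosodisulfonate (Fremy's salt), [K+].[K+].[O]N(S(=O)(=O)[O-])S(=O)(=O)[O-]
Why: Teuber oxidation, in which the nitroxyl radical abstracts the naphthol hydrogen and a second equivalent adds at the free para position C4 (C2 is blocked by OMe) to give the 2-methoxy-1,4-naphthoquinone, while the benzyl-protected guaiacol rings cannot be oxidised.

Step 14
Reactants: 19 8-Ar-6-(ArCH2)-2-methoxy-7-methylnaphthalene-1,4-dione
Product: 21 larreantin, via naphthalene-1,4-diol 20 (not isolated)
Conditions: H2 (1 atm), Pd/C, EtOAc–MeOH, rt; filter; air, rt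
Reagents that add atoms: none
Why: Hydrogenolysis of the two aryl benzyl ethers over Pd/C also reduces the quinone to its hydroquinone, and autoxidation of this electron-rich naphthalene-1,4-diol in air should return the quinone.

**Compound list**

1 | 4-bromo-2-methoxyphenol | COc1cc(Br)ccc1O | starting material
2 | 1-(benzyloxy)-4-bromo-2-methoxybenzene | COc1cc(Br)ccc1OCc1ccccc1 | intermediate
3 | [4-(benzyloxy)-3-methoxyphenyl]magnesium bromide | COc1cc([Mg]Br)ccc1OCc1ccccc1 | intermediate (not isolated)
4 | 1-(benzyloxy)-4-(2-bromoprop-2-en-1-yl)-2-methoxybenzene | C=C(Br)Cc1ccc(OCc2ccccc2)c(OC)c1 | intermediate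
5 | 3-[4-(benzyloxy)-3-methoxyphenyl]prop-1-en-2-yllithium | [Li]C(=C)Cc1ccc(OCc2ccccc2)c(OC)c1 | intermediate (not isolated)
6 | rac-3-{[4-(benzyloxy)-3-methoxyphenyl]methyl}but-3-en-2-ol (one enantiomer drawn) | C[C@H](O)C(=C)Cc1ccc(OCc2ccccc2)c(OC)c1 | intermediate
7 | o-vanillin (2-hydroxy-3-methoxybenzaldehyde) | COc1cccc(C=O)c1O | starting material
8 | 3-methoxy-2-(methoxymethoxy)benzaldehyde | COCOc1c(OC)cccc1C=O | intermediate
9 | 6-bromo-3-methoxy-2-(methoxymethoxy)benzaldehyde | COCOc1c(OC)ccc(Br)c1C=O | intermediate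
10 | [4-(benzyloxy)-3-methoxyphenyl]lithium | [Li]c1ccc(OCc2ccccc2)c(OC)c1 | intermediate (not isolated)
11 | rac-[4-(benzyloxy)-3-methoxyphenyl][6-bromo-3-methoxy-2-(methoxymethoxy)phenyl]methanol (one enantiomer drawn) | COCOc1c(OC)ccc(Br)c1[C@H](O)c1ccc(OCc2ccccc2)c(OC)c1 | intermediate
12 | [4-(benzyloxy)-3-methoxyphenyl][6-bromo-3-methoxy-2-(methoxymethoxy)phenyl]methanone | COCOc1c(OC)ccc(Br)c1C(=O)c1ccc(OCc2ccccc2)c(OC)c1 | intermediate
13 | 9-{2-{[4-(benzyloxy)-3-methoxyphenyl]methyl}-3-[(9-borabicyclo[3.3.1]nonan-9-yl)oxy]butyl}-9-borabicyclo[3.3.1]nonane (mixture of diastereomers) | CC(OB1C2CCCC1CCC2)C(Cc1ccc(OCc2ccccc2)c(OC)c1)CB1C2CCCC1CCC2 | intermediate (not isolated)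
14 | 4-{2-[4-(benzyloxy)-3-methoxybenzoyl]-4-methoxy-3-(methoxymethoxy)phenyl}-3-{[4-(benzyloxy)-3-methoxyphenyl]methyl}butan-2-ol (racemic mixture of diastereomers) | CC(O)C(Cc1ccc(OCc2ccccc2)c(OC)c1)Cc1ccc(OC)c(OCOC)c1C(=O)c1ccc(OCc2ccccc2)c(OC)c1 | intermediate
15 | rac-4-{2-[4-(benzyloxy)-3-methoxybenzoyl]-4-methoxy-3-(methoxymethoxy)phenyl}-3-{[4-(benzyloxy)-3-methoxyphenyl]methyl}butan-2-one (one enantiomer drawn) | CC(=O)[C@H](Cc1ccc(OCc2ccccc2)c(OC)c1)Cc1ccc(OC)c(OCOC)c1C(=O)c1ccc(OCc2ccccc2)c(OC)c1 | intermediate
16 | rac-1-[4-(benzyloxy)-3-methoxyphenyl]-3-{[4-(benzyloxy)-3-methoxyphenyl]methyl}-7-methoxy-8-(methoxymethoxy)-2-methyl-3,4-dihydronaphthalene (one enantiomer drawn) | COCOc1c(OC)ccc2c1C(c1ccc(OCc3ccccc3)c(OC)c1)=C(C)[C@H](Cc1ccc(OCc3ccccc3)c(OC)c1)C2 | intermediate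
17 | 1-[4-(benzyloxy)-3-methoxyphenyl]-3-{[4-(benzyloxy)-3-methoxyphenyl]methyl}-7-methoxy-8-(methoxymethoxy)-2-methylnaphthalene | COCOc1c(OC)ccc2cc(Cc3ccc(OCc4ccccc4)c(OC)c3)c(C)c(-c3ccc(OCc4ccccc4)c(OC)c3)c12 | intermediate
18 | 8-[4-(benzyloxy)-3-methoxyphenyl]-6-{[4-(benzyloxy)-3-methoxyphenyl]methyl}-2-methoxy-7-methylnaphthalen-1-ol | COc1ccc2cc(Cc3ccc(OCc4ccccc4)c(OC)c3)c(C)c(-c3ccc(OCc4ccccc4)c(OC)c3)c2c1O | intermediate
19 | 8-[4-(benzyloxy)-3-methoxyphenyl]-6-{[4-(benzyloxy)-3-methoxyphenyl]methyl}-2-methoxy-7-methylnaphthalene-1,4-dione | COC1=CC(=O)c2cc(Cc3ccc(OCc4ccccc4)c(OC)c3)c(C)c(-c3ccc(OCc4ccccc4)c(OC)c3)c2C1=O | intermediate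
20 | 8-(4-hydroxy-3-methoxyphenyl)-6-[(4-hydroxy-3-methoxyphenyl)methyl]-2-methoxy-7-methylnaphthalene-1,4-diol | COc1cc(O)c2cc(Cc3ccc(O)c(OC)c3)c(C)c(-c3ccc(O)c(OC)c3)c2c1O | intermediate (not isolated)
21 | larreantin, 8-(4-hydroxy-3-methoxyphenyl)-6-[(4-hydroxy-3-methoxyphenyl)methyl]-2-methoxy-7-methylnaphthalene-1,4-dione | COC1=CC(=O)c2cc(Cc3ccc(O)c(OC)c3)c(C)c(-c3ccc(O)c(OC)c3)c2C1=O | target

**Step count and risks**

Total step count: 14. Longest linear sequence: 11 steps (o-vanillin 7 through steps 4–14).

Steps most likely to fail: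

1. Step 10 (McMurry ring closure). The coupling may stop at the titanium pinacolate, which is slow to deoxygenate next to the ortho-substituted aryl ring. The benzophenone may also be reduced on its own before it couples, or the carbonyl-chelated MOM group may be lost. The fallback forms the same bond in two stages and sets out from 15. SmI2 (THF, t-BuOH, −78 °C → rt) should effect ketyl–carbonyl pinacol cyclisation to the cis-diol 1-Ar-3-(ArCH2)-7-methoxy-8-(methoxymethoxy)-2-methyl-1,2,3,4-tetrahydronaphthalene-1,2-diol F1. 1,1'-Thiocarbonyldiimidazole (toluene, reflux) should convert this into the cyclic thiocarbonate F2. P(OMe)3 at reflux (Corey–Winter olefination, syn elimination) should then deliver the alkene and bring the route back at 16.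

2. Step 11 (DDQ aromatisation). Once the ring is aromatic, hydride abstraction may continue at the doubly benzylic CH2 of the side chain or at a benzyl ether methylene, giving over-oxidation. The fallback replaces the external oxidant by an internal redox and sets out from 16. HCl in MeOH–THF should remove the MOM group to give the phenol rac-8-Ar-6-(ArCH2)-2-methoxy-7-methyl-5,6-dihydronaphthalen-1-ol F3. (KO3S)2NO oxidation at the free para position should give the p-quinone rac-8-Ar-6-(ArCH2)-2-methoxy-7-methyl-5,6-dihydronaphthalene-1,4-dione F4. Catalytic Et3N in CH2Cl2 under argon should move the C5 and C6 hydrogens to the quinone oxygens by two prototropic shifts, driven by aromatisation of both rings, to give 8-Ar-6-(ArCH2)-2-methoxy-7-methylnaphthalene-1,4-diol F5. Air should oxidise this to the quinone, so the route is rejoined at 19 and steps 12 and 13 are not needed.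

3. Step 8 (hydroboration and B-alkyl Suzuki–Miyaura coupling). Hydroboration of the 1,1-disubstituted alkene beside the borinate may be incomplete. The β-branched alkyl group may also undergo β-hydride elimination or protodeboronation during transmetalation, so that the aryl bromide is merely reduced. The fallback is a Heck arylation of the allylic alcohol 6 with the bromobenzophenone 12 (Pd(OAc)2, Bu4NCl, NaHCO3, DMF, 90 °C). Carbopalladation at the terminal CH2, β-hydride elimination towards the carbinol C–H and tautomerisation of the enol should give the diketone directly. It sets out from 6 and 12, comes back at 15, makes step 9 unnecessary and forms no new compound (entry F0 below).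

**Further compounds**

F1 | step 10 | 1-[4-(benzyloxy)-3-methoxyphenyl]-3-{[4-(benzyloxy)-3-methoxyphenyl]methyl}-7-methoxy-8-(methoxymethoxy)-2-methyl-1,2,3,4-tetrahydronaphthalene-1,2-diol (cis-diol, racemic, mixture at C3) | COCOc1c(OC)ccc2c1C(O)(c1ccc(OCc3ccccc3)c(OC)c1)C(C)(O)C(Cc1ccc(OCc3ccccc3)c(OC)c1)C2
F2 | step 10 | cyclic thiocarbonate of F1, 9b-[4-(benzyloxy)-3-methoxyphenyl]-4-{[4-(benzyloxy)-3-methoxyphenyl]methyl}-8-methoxy-9-(methoxymethoxy)-3a-methyl-3a,4,5,9b-tetrahydronaphtho[1,2-d][1,3]dioxole-2-thione (cis ring fusion, racemic, mixture at C4) | COCOc1c(OC)ccc2c1C1(c3ccc(OCc4ccccc4)c(OC)c3)OC(=S)OC1(C)C(Cc1ccc(OCc3ccccc3)c(OC)c1)C2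
F3 | step 11 | rac-8-[4-(benzyloxy)-3-methoxyphenyl]-6-{[4-(benzyloxy)-3-methoxyphenyl]methyl}-2-methoxy-7-methyl-5,6-dihydronaphthalen-1-ol (one enantiomer drawn) | COc1ccc2c(c1O)C(c1ccc(OCc3ccccc3)c(OC)c1)=C(C)[C@H](Cc1ccc(OCc3ccccc3)c(OC)c1)C2
F4 | step 11 | rac-8-[4-(benzyloxy)-3-methoxyphenyl]-6-{[4-(benzyloxy)-3-methoxyphenyl]methyl}-2-methoxy-7-methyl-5,6-dihydronaphthalene-1,4-dione (one enantiomer drawn) | COC1=CC(=O)C2=C(C1=O)C(c1ccc(OCc3ccccc3)c(OC)c1)=C(C)[C@H](Cc1ccc(OCc3ccccc3)c(OC)c1)C2
F5 | step 11 | 8-[4-(benzyloxy)-3-methoxyphenyl]-6-{[4-(benzyloxy)-3-methoxyphenyl]methyl}-2-methoxy-7-methylnaphthalene-1,4-diol | COc1cc(O)c2cc(Cc3ccc(OCc4ccccc4)c(OC)c3)c(C)c(-c3ccc(OCc4ccccc4)c(OC)c3)c2c1O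
F0 | step 8 | none | none
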